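**Retrosynthetic overview**

- Labels: ring A is the 5-bromo-2-hydroxyphenyl ring; in ring B, B1 is C–O(ether), B2 C–OH, B3 C–Br, B4 C–H, B5 C–Br, B6 C–Br. The route rests on B6: its bromine lies ortho to the ether oxygen and meta to the hydroxyl while B4, para to the ether oxygen, is unsubstituted. Hydroxyl-directed bromination can supply only B3–Br and B5–Br, so B6 has to enter as a ready-made C–Br carbon.
- Target ⇐ O-demethylation of ring A ⇐ dibromination at B3 and B5 of a 3-bromo-2-aryloxyphenol (B6–Br in place, ring A still a methyl ether).
- That phenol ⇐ aromatisation of a 2-aryloxy-3-bromocyclohexa-2,4-dienone ketal. Acid opening of such a ketal aromatises with one C–O bond retained, so a 1,3-dioxane is used: the ether left on B2 is then a 3-hydroxypropyl ether, removable by oxidation and β-elimination without touching the ring A methyl ether.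
- Dienone ketal ⇐ dibromocarbene addition to the B1=B5 bond of a five-membered aryl enol ether ketal and cyclopropyl-to-allyl opening. B6 is inserted between B1 and B5 and the cyclopentene becomes ring B (the only ring made; ring A is bought).
- Five-membered precursor ⇐ ketalisation of the 2-aryloxycyclopent-2-enone ⇐ 2,3-epoxycyclopentanone + 5-bromo-2-methoxyphenol ⇐ cyclopent-2-en-1-one.

Key step: step 4

Remark: the target has no stereocentre; chiral intermediates are racemic and are drawn with relative configuration only.
Remark: 1,3-bis(trimethylsilyloxy)propane is taken as a purchasable reagent (otherwise one silylation from propane-1,3-diol).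

**Route**

Step 1
Reactants: 1 cyclopent-2-en-1-one
Product: 2 6-oxabicyclo[3.1.0]hexan-2-one (2,3-epoxycyclopentan-1-one, racemic, cis-fused)
Conditions: H2O2 (30% aq), NaOH (cat.), MeOH, 0 °C
Reagents that add atoms: hydrogen peroxide, OO
Why: Weitz–Scheffer nucleophilic epoxidation: hydroperoxide adds to the β-carbon of the enone and the enolate closes on the O–O bond, which can only give the cis-fused racemic epoxide, whose two stereocentres are erased again in step 2.

Step 2
Reactants: 2 6-oxabicyclo[3.1.0]hexan-2-one; 3 5-bromo-2-methoxyphenol
Product: 5 2-(5-bromo-2-methoxyphenoxy)cyclopent-2-en-1-one, via trans-hydroxy ketone 4 (not isolated)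
Conditions: Cs2CO3 (0.3 equiv), DMF, 0 °C → 50 °C
Reagents that add atoms: none
Why: Base-mediated epoxide opening followed by E1cB dehydration, the known route from α,β-epoxy ketones and phenols to 2-aryloxy enones: the phenoxide of 3 attacks the carbonyl-activated α-carbon with inversion (trans hydroxy ether 4, racemic), loss of water then removes both stereocentres, and the aryl bromide is inert under these metal-free conditions.

Step 3
Reactants: 5 2-(5-bromo-2-methoxyphenoxy)cyclopent-2-en-1-one; 6 1,3-bis(trimethylsilyloxy)propane
Product: 7 1-(5-bromo-2-methoxyphenoxy)-6,10-dioxaspiro[4.5]dec-1-ene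
Conditions: TMSOTf (cat.), CH2Cl2, −78 → −20 °C; pyridine quench
Reagents that add atoms: 1,3-bis(trimethylsilyloxy)propane (compound 6), C[Si](C)(C)OCCCO[Si](C)(C)C
Why: Noyori ketalisation: TMSOTf-catalysed exchange of the carbonyl oxygen for the bis-silyl diol at low temperature, driven by formation of hexamethyldisiloxane and free of water and of equilibrating protic acid, so the double bond should stay on B1=B5; the 1,3-dioxane is chosen over a dioxolane so that the oxygen left on B2 after step 5 carries a 3-hydroxypropyl chain that step 6 can remove.

Step 4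
Reactants: 7 1-(5-bromo-2-methoxyphenoxy)-6,10-dioxaspiro[4.5]dec-1-ene; 8 bromoform
Product: 11 8-bromo-7-(5-bromo-2-methoxyphenoxy)-1,5-dioxaspiro[5.5]undeca-7,9-diene, via dibromocyclopropane 9 (not isolated), via allylic bromide 10 (not isolated)
Conditions: CHBr3 (2 equiv), KOtBu (5 equiv), hexane–toluene, −20 °C → rt, then 40 °C
Reagents that add atoms: bromoform (compound 8), BrC(Br)Br
Why: Dibromocarbene, formed from bromoform 8 by deprotonation and loss of bromide, adds as a singlet electrophile in a concerted [2+1] cycloaddition to the B1=B5 enol ether bond of 7, the only electron-rich alkene in the molecule, to give the cis-fused 6,6-dibromobicyclo[3.1.0]hexane 9. The aryloxy oxygen on B1 then assists ionisation of the endo bromide with disrotatory two-electron electrocyclic opening of the B1–B5 bond, so the three-membered and five-membered rings merge into the six-membered ring B with the new carbon B6 between B1 and B5 (ring B is closed by one-carbon ring enlargement, cyclopropyl to allyl cation, not by an end-to-end cyclisation); the 2-bromoallyl ion pair collapses to allylic bromide 10, from which KOtBu removes HBr across B5–B4. The closest known reaction type is the dihalocarbene ring expansion of cyclic alkyl and silyl enol ethers to 2-halocycloalkenones and of cyclopentadienes and indenes to halo-arenes. No stereocentre survives: 9 and 10 are racemic intermediates and 11 is achiral. The step needs chemoselectivity for the enol ether over the anisole ring A, which the low reactivity of a benzene ring towards dihalocarbenes provides, and insertion on the B1–B5 side and not next to B2, which is fixed because B2 is a saturated ketal carbon and B1=B5 is the only C=C; the basic, anhydrous medium leaves the ketal and the aryl bromide untouched.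

Step 5
Reactants: 11 8-bromo-7-(5-bromo-2-methoxyphenoxy)-1,5-dioxaspiro[5.5]undeca-7,9-diene
Product: 12 3-[3-bromo-2-(5-bromo-2-methoxyphenoxy)phenoxy]propan-1-ol
Conditions: camphorsulfonic acid (cat.), CH2Cl2 (anhydrous), 0 °C → rt
Reagents that add atoms: none
Why: Acid-catalysed aromatising ketal opening (E1 loss of an alcohol from a cyclohexa-2,4-dienone ketal): ionisation of one ketal C–O bond gives a 1-alkoxycyclohexadienyl (arenium) cation that loses the B3 proton faster than it could be hydrated, so ring B aromatises with one C–O bond retained as the 3-hydroxypropyl ether, and the anhydrous medium spares the aryl enol ether from hydrolysis before that happens.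

Step 6
Reactants: 12 3-[3-bromo-2-(5-bromo-2-methoxyphenoxy)phenoxy]propan-1-ol
Product: 14 3-bromo-2-(5-bromo-2-methoxyphenoxy)phenol, via aryloxypropanal 13 (not isolated)
Conditions: Dess–Martin periodinane, CH2Cl2, 0 °C → rt; aq Na2S2O3 wash; then DBU, CH2Cl2, rt; dilute HCl work-up
Reagents that add atoms: none
Why: Dess–Martin oxidation followed by retro-oxa-Michael (E1cB) cleavage: the aldehyde places the B2 aryloxy group β to an acidic C–H, so DBU expels the phenoxide with release of acrolein, while the methyl ether of ring A has no such pathway and stays in place.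

Step 7
Reactants: 14 3-bromo-2-(5-bromo-2-methoxyphenoxy)phenol
Product: 15 3,4,6-tribromo-2-(5-bromo-2-methoxyphenoxy)phenol
Conditions: Br2 (2.05 equiv), CH2Cl2, −20 → 0 °C
Reagents that add atoms: bromine, BrBr
Why: Electrophilic aromatic bromination directed by the free hydroxyl on B2 to its ortho (B3) and para (B5) positions: the phenol ring should react far faster than the anisole-type ring A, whose position para to the methoxy group already carries bromine, and with two equivalents B4, meta to the hydroxyl, is left as C–H.

Step 8
Reactants: 15 3,4,6-tribromo-2-(5-bromo-2-methoxyphenoxy)phenol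
Product: 16 3,4,6-tribromo-2-(5-bromo-2-hydroxyphenoxy)phenol (target)
Conditions: BBr3 (3 equiv), CH2Cl2, −78 °C → rt; H2O
Reagents that add atoms: none
Why: Lewis acid-mediated aryl methyl ether cleavage: BBr3 coordinates the methoxy oxygen of ring A and bromide removes the methyl group by SN2, the diaryl ether and the aryl bromides being inert, and aqueous work-up hydrolyses the aryl borates to the two free hydroxyls.

**Compound list**

1 | cyclopent-2-en-1-one | O=C1C=CCC1 | starting material
2 | 6-oxabicyclo[3.1.0]hexan-2-one (2,3-epoxycyclopentan-1-one; racemic, cis-fused) | O=C1CC[C@H]2O[C@@H]12 | intermediate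
3 | 5-bromo-2-methoxyphenol | COc1ccc(Br)cc1O | starting material
4 | trans-2-(5-bromo-2-methoxyphenoxy)-3-hydroxycyclopentan-1-one (racemic) | O=C1CC[C@@H](O)[C@@H]1Oc1cc(Br)ccc1OC | intermediate (not isolated)
5 | 2-(5-bromo-2-methoxyphenoxy)cyclopent-2-en-1-one | COc1ccc(Br)cc1OC1=CCCC1=O | intermediate
6 | 1,3-bis(trimethylsilyloxy)propane | C[Si](C)(C)OCCCO[Si](C)(C)C | starting material
7 | 1-(5-bromo-2-methoxyphenoxy)-6,10-dioxaspiro[4.5]dec-1-ene | COc1ccc(Br)cc1OC1=CCCC12OCCCO2 | intermediate
8 | bromoform | BrC(Br)Br | starting material
9 | 6,6-dibromo-1-(5-bromo-2-methoxyphenoxy)spiro[bicyclo[3.1.0]hexane-2,2'-[1,3]dioxane] (racemic, cis-fused) | BrC1(Br)[C@@H]2CCC3(OCCCO3)[C@]12Oc1cc(Br)ccc1OC | intermediate (not isolated)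
10 | 8,9-dibromo-7-(5-bromo-2-methoxyphenoxy)-1,5-dioxaspiro[5.5]undec-7-ene (racemic) | COc1ccc(Br)cc1OC1=C(Br)C(Br)CCC12OCCCO2 | intermediate (not isolated)
11 | 8-bromo-7-(5-bromo-2-methoxyphenoxy)-1,5-dioxaspiro[5.5]undeca-7,9-diene | COc1ccc(Br)cc1OC1=C(Br)C=CCC12OCCCO2 | intermediate
12 | 3-[3-bromo-2-(5-bromo-2-methoxyphenoxy)phenoxy]propan-1-ol | COc1ccc(Br)cc1Oc1c(Br)cccc1OCCCO | intermediate
13 | 3-[3-bromo-2-(5-bromo-2-methoxyphenoxy)phenoxy]propanal | COc1ccc(Br)cc1Oc1c(Br)cccc1OCCC=O | intermediate (not isolated)
14 | 3-bromo-2-(5-bromo-2-methoxyphenoxy)phenol | COc1ccc(Br)cc1Oc1c(O)cccc1Br | intermediate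
15 | 3,4,6-tribromo-2-(5-bromo-2-methoxyphenoxy)phenol | COc1ccc(Br)cc1Oc1c(O)c(Br)cc(Br)c1Br | intermediate
16 | 3,4,6-tribromo-2-(5-bromo-2-hydroxyphenoxy)phenol | Oc1ccc(Br)cc1Oc1c(O)c(Br)cc(Br)c1Br | target

**Step count and risks**

Total step count: 8. Longest linear sequence: 8 steps (1 → 16).

The three steps most likely to fail, riskiest first:

Step 4. Carbene transfer may be slow or unselective, because the enol ether is deactivated by the O-aryl group and by the neighbouring ketal. Carbene decay, insertion next to the ketal oxygens, or capture of the allyl cation by tert-butoxide could then outrun the ring enlargement. Base-induced loss of the ketal alkoxide from 11 would be harmless, since it only anticipates step 5. The fallback gives up the ring enlargement and buys ring B. It sets out from phenol 3 and comes back at 14. Nucleophilic aromatic substitution of commercial 3-bromo-2-fluorobenzaldehyde (O=Cc1cccc(Br)c1F) by 3 (K2CO3, DMF, 90 °C), with the formyl group activating the fluoride, should give 3-bromo-2-(5-bromo-2-methoxyphenoxy)benzaldehyde F1. Baeyer–Villiger (Dakin-type) oxidation with mCPBA in CH2Cl2 should give 3-bromo-2-(5-bromo-2-methoxyphenoxy)phenyl formate F2, and methanolysis (K2CO3, MeOH) releases 14, with B6–Br carried in by the aldehyde.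

Step 3. Acid may move the double bond out of B1=B5, the diol may add in conjugate fashion, or the exchange may stall at the hindered, electron-poor carbonyl. The fallback makes the ketal first and the C–O bond last. It sets out from 1 and comes back at 7. α-Iodination of 1 (I2, pyridine, CH2Cl2) gives 2-iodocyclopent-2-en-1-one F3. Classical ketalisation (propane-1,3-diol, TsOH cat., benzene, Dean–Stark), in which the halogen on the α-carbon holds the double bond in place, gives 1-iodo-6,10-dioxaspiro[4.5]dec-1-ene F4. Ullmann-type O-vinylation of phenol 3 with F4 (CuI, N,N-dimethylglycine, Cs2CO3, dioxane, 90 °C) should then form aryl enol ether 7, the alkenyl iodide reacting well before the aryl bromide.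

Step 2. The sensitive epoxy ketone may self-condense or rearrange under base before it is opened, or the phenoxide may attack the β-carbon. The fallback forms the C–O bond by alkylation and introduces the double bond afterwards. It sets out from 3 and comes back at 5. O-Alkylation of 3 with commercial 2-chlorocyclopentan-1-one (O=C1CCCC1Cl; K2CO3, acetone, reflux) gives 2-(5-bromo-2-methoxyphenoxy)cyclopentan-1-one F5. Equilibrating silylation (TMSOTf, Et3N, CH2Cl2, rt) should give the more substituted, aryloxy-bearing silyl enol ether {[2-(5-bromo-2-methoxyphenoxy)cyclopent-1-en-1-yl]oxy}trimethylsilane F6, since the α-aryloxy C–H is the more acidic one. Saegusa–Ito oxidation (Pd(OAc)2, MeCN, rt) then gives enone 5 by β-hydride elimination from the only neighbouring CH2.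

**Further compounds**

F1 | step 4 | 3-bromo-2-(5-bromo-2-methoxyphenoxy)benzaldehyde | COc1ccc(Br)cc1Oc1c(Br)cccc1C=O
F2 | step 4 | 3-bromo-2-(5-bromo-2-methoxyphenoxy)phenyl formate | COc1ccc(Br)cc1Oc1c(Br)cccc1OC=O
F3 | step 3 | 2-iodocyclopent-2-en-1-one | O=C1CCC=C1I
F4 | step 3 | 1-iodo-6,10-dioxaspiro[4.5]dec-1-ene | IC1=CCCC12OCCCO2
F5 | step 2 | 2-(5-bromo-2-methoxyphenoxy)cyclopentan-1-one (racemic) | COc1ccc(Br)cc1OC1CCCC1=O
F6 | step 2 | {[2-(5-bromo-2-methoxyphenoxy)cyclopent-1-en-1-yl]oxy}trimethylsilane | COc1ccc(Br)cc1OC1=C(O[Si](C)(C)C)CCC1
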